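## Structural features

The target is a trans-fused hydroazulene. In guaiane numbering, the cyclopentane (C1–C5) carries an α-epoxide across C3–C4 with the C15 methyl on C4. The cycloheptane (C1, C5–C10) carries a β-isopropyl group on C7, the isovanillate ester on the 8β-oxygen, and a tertiary carbinol at C10 (10α-OH, 10β-methyl). The seven stereocentres form a contiguous run C3–C4–C5–C1–C10 and a pair C7–C8, separated only by the methylenes C6 and C9. Fragile groups are the trisubstituted epoxide (acid), the tertiary alcohol (ionisation, elimination), the aryl ester (base, acyl transfer) and the free phenol. The real difficulty is to relate the ring-fusion centres C1/C5 and the quaternary C10 to the remote C7/C8 pair across a flexible seven-membered ring, with H-1 and H-5 trans and the C7/C8 substituents cis. C1 is bonded to both C10 and C5, so removing C1 from the cycloheptane leaves a six-membered ring C5–C6–C7–C8–C9–C10, and the C1–C5 bond is shared by both rings. The key step uses exactly this: a cyclohexane bearing a vinyl group (C1=C2) on C10 and a C4–C3 acetal chain on C5 is turned into the bicycle by forming C2–C3 and moving C5 from C10 to C1.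

## Logic of the disconnections

29 ⇒ 28: the phenolic O–H is traced back to an O–Si bond. The free phenol would compete in the esterification and is best unmasked last. The demand is a fluoride deprotection mild enough for the epoxide and the aryl ester.

28 ⇒ 27: the two C–O bonds of the epoxide are cut back to the C3=C4 alkene. The most acid-sensitive group is thus introduced in the penultimate step. The forward step needs oxygen delivery to the α face of a trisubstituted cyclopentene.

27 ⇒ 23 + 26: the C8 O–acyl bond is cut, which makes the route convergent. 26 comes from 24 through 25 by silylation. The forward step must acylate the secondary 8β-OH and leave the tertiary 10α-OH alone.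

23 ⇒ 22 ⇒ 21 ⇒ 20: the C8–H bond is cut (ketone 22), because the cryptone chemistry delivers the C8 oxygen trans to the isopropyl group and the target needs it cis. The C8–O–Si bond of 20 is the protected form. The demand is a hydride delivery to the α face of C8, for which the 10α-OH is the handle.

20 ⇒ 19 ⇒ 18 ⇒ 17 ⇒ 16: the C3=C4 alkene is traced to the enol triflate 19, the ketone 18, the alcohol 17 and the benzyl ether 16. The C3 oxygen is what the cationic ring closure leaves behind; passing through the ketone erases C3 and C4 as stereocentres. The demand is enolisation of 18 toward C4 and not toward C2.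

16 ⇒ 15: the C10–C14 bond is cut to the C10 ketone. This removes the quaternary carbinol and exposes the retron of the key step. The forward step must bring methyl to the β face.

15 ⇒ 13 (through 14): C2–C3 and C1–C5 are cut and C10–C5 is re-formed. Two rings and the ring-fusion bond are exchanged for a monocyclic cyclohexane whose stereocentres C5 and C7 are already in place. The demands are a π-cyclisation onto an unactivated vinyl group, a stereoretentive shift of C5, and a final equilibration of C1.

13 ⇒ 12 ⇒ 11: the O–Si bond and then the C10–C1 bond are cut, giving the ketone 11 and a vinyl anion. The demand is addition without enolising the epimerisable C5 centre.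

11 ⇒ 10 ⇒ 9: the two acetal C–O bonds are cut to the aldehyde 10, and C3=O is traced to the terminal alkene of 9. The demand is that both operations leave the ketone and its α-centre alone.

9 ⇒ 8: the C4–C5 bond is cut and the C–O bond of an allyl enol ether is re-formed (Claisen retron). The branched C4 unit and the C5 stereocentre then come from one sigmatropic shift. The demand is bond formation at C5 on the face opposite the isopropyl group.

8 ⇒ 4 + 6 (through 7), 6 ⇒ 5: the enol ether C–O bond is cut to the ketone 4 and the crotyl donor 6, made from 5. The demand is enol ether formation toward C5 and not toward C9.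

4 ⇒ 3 ⇒ 2 ⇒ 1: the O–Si bond, then the C9–H bond (epoxide 2), then the epoxide oxygen are removed, arriving at 1. C7 is bought with 1 and controls C8. The demand is that the base-sensitive 1 is not racemised.

## Other disconnections considered

Alternative 1: The cut is C9–C10. The precursor is the seco-diketone A1, a trans-1,2-disubstituted cyclopentene with an acetyl group on C1 and a 4-bromo-2-isopropyl-3-oxobutyl chain on C5. In the forward step SmI2 reduces the C–Br bond to a samarium enolate (trivalent samarium) at C9, which adds to the methyl ketone and closes the seven-membered ring as the β-hydroxy ketone A2.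
- In its favour: A2 is identical with 22, so the 8α-silyloxy detour and the whole C3 deoxygenation sequence of the chosen plan disappear. On these points the alternative is the better plan.
- In its favour: the trans relationship at C1/C5 would rest on an epimerisable acetyl-bearing carbon of a simple cyclopentane. This is at least the equal of the C1 equilibration used here.
- Against it: C10 is created in the closure of a floppy chain, so its configuration depends on the shape of a seven-membered chelated aldolate. The chosen plan adds methyl to a preformed trans-fused ring.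
- Against it: A1 needs C5 and C7 related across an open-chain methylene, with C7 α to the ketone that must be brominated regioselectively at C9. The aldolate A2 can also revert under Lewis-acidic samarium.
- Comparison: the mechanism is anionic and reversible, against a cationic and irreversible one. The end game is shorter, but the saving is probably spent on assembling A1 with acyclic stereocontrol.

Alternative 2: The cut is the skeletal change C1–C5 formed, C5–C10 broken. The cross-conjugated eudesmadienone A3 is irradiated in aqueous acetic acid and rearranges, with capture of water at C10, to the hydroxy enone A4.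
- In its favour: one operation makes the hydroazulene, and H-1 and the 10α-hydroxyl follow stereospecifically from the angular methyl group. This is better than the chosen plan, which needs an equilibration and a face-selective methyl addition for the same two centres.
- In its favour: the 8β-oxygen is already in place, and the precursor is built with six-membered-ring stereocontrol from a carvone-derived ketone.
- Against it: in A4, C5 is sp2, so the 5β-hydrogen must be created late by reducing a tetrasubstituted enone in a flexible bicycle. The chosen plan carries C5 through a stereoretentive shift and is better on this point.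
- Against it: the C3 ketone then needs the same triflate-and-reduction sequence (equal), the acetate must be exchanged for the aryl ester, the eudesmane must be oxygenated at C8, and a photoreaction in aqueous acid has to tolerate the tertiary alcohol it creates.
- Comparison: the step count is comparable; stereochemical risk moves from C1/C10 to C5.

Alternative 3: The cut is C1–C10 and C1–C5, with C1 as a one-carbon insert. The silyl enol ether A5 is cyclopropanated (Et2Zn, CH2I2), oxidised with FeCl3 so that the internal cyclopropane bond opens, and HCl is lost with NaOAc to give the cycloheptenone A6.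
- In its favour: this is the shortest way to the seven-membered ring from a ketone of the same kind as 4. It is regiospecific once A5 is in hand and needs no weak π-nucleophile. For the ring enlargement alone it is better than the chosen plan.
- Equal points: cryptone supplies C7/C8 in the same way, and the regiochemistry of A5 is the same problem as step 5.
- Against it: in A6 both C1 and C5 are sp2. C5 must then be created by conjugate addition to a flexible cycloheptenone with only the remote C7 substituent to guide it. The cyclopentane (C2–C4, two more bonds) must be annulated separately and trans.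
- Against it: the β-silyloxy enone is more prone to elimination than the saturated ketone 14/15.
- Comparison: the chosen key step forms both rings and conserves C5, which is the decisive difference. Overall the alternative would not be shorter.

Key step: step 11

Assumption: 1, 5 and 24 are taken as purchasable in the optical and geometric purity needed; 1 is sold as a natural isolate.

Numbering: guaiane numbering is used for every intermediate. C10 is the carbonyl carbon of 1, C9 and C8 its alkene carbons, C7 the isopropyl-bearing carbon, C6 and C5 the remaining ring carbons. β is the face of the isopropyl group.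

Correction of the structures: the chair Claisen rearrangement of the (E)-crotyl ether joins C4 to C5 so that, after ring closure, the C4 methyl is cis to H-5 (4β-methyl, 4αH), not the epimer given in the brief. Compounds 9–18 are therefore written with the 4β-methyl group. The C3 benzyloxy group is written in the equatorial position of the cyclisation chair (3α). Both centres are erased at 18/19, so the target is unaffected, and the corrected C4 epimer places the methyl group equatorial in the key step.

Precursor design: the C8 ether is kept bulky and non-chelating (TIPS). The tertiary alcohol is silylated through its potassium alkoxide, because silyl triflates ionise acetals. The equilibration of C1 is run in the same flask with methoxide.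

Step 1
Reactants: 1 (R)-cryptone, (4R)-4-isopropylcyclohex-2-en-1-one
Product: 2 (1R,5R,6R)-5-isopropyl-7-oxabicyclo[4.1.0]heptan-2-one (8α,9α-epoxide, trans to the isopropyl group)
Conditions: 30% H2O2, NaOH (0.2 equiv), MeOH, 0 °C
Reagents that add atoms: hydrogen peroxide, OO
Why: Weitz–Scheffer nucleophilic epoxidation; hydroperoxide adds to C8 anti to the neighbouring isopropyl group, which fixes the 7,8-trans pair. Low temperature and substoichiometric base limit γ-deprotonation, the path by which 1 would racemise.

Step 2
Reactants: 2 (1R,5R,6R)-5-isopropyl-7-oxabicyclo[4.1.0]heptan-2-one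
Product: 3 (3S,4R)-3-hydroxy-4-isopropylcyclohexan-1-one (8α-hydroxy ketone)
Conditions: (PhSe)2, NaBH4, EtOH; AcOH; 0 → 23 °C
Reagents that add atoms: none
Why: Reductive opening of an α,β-epoxy ketone at the Cα–O bond by benzeneselenolate (displacement at C9, then deselenation to the enol). The medium is nearly neutral, so the β-hydroxy ketone should not dehydrate, and the C8–O bond is not touched.

Step 3
Reactants: 3 (3S,4R)-3-hydroxy-4-isopropylcyclohexan-1-one
Product: 4 (3S,4R)-4-isopropyl-3-(triisopropylsilyloxy)cyclohexan-1-one
Conditions: i-Pr3SiOTf, 2,6-lutidine, CH2Cl2, −78 °C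
Reagents that add atoms: triisopropylsilyl triflate, CC(C)[Si](C(C)C)(C(C)C)OS(=O)(=O)C(F)(F)F
Why: O-silylation by a silyl triflate is faster than enolisation at −78 °C. The bulky, weakly basic silyl ether later shields C9 and does not chelate SnCl4.

Step 4
Reactants: 5 (E)-but-2-en-1-ol
Product: 6 (E)-(but-2-enyloxy)trimethylsilane
Conditions: Me3SiCl, Et3N, Et2O, 0 → 23 °C; distillation
Reagents that add atoms: chlorotrimethylsilane, C[Si](C)(C)Cl
Why: Routine O-silylation; the silyl ether is the alkoxy donor for the acid-free ketalisation of step 5.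

Step 5
Reactants: 4 (3S,4R)-4-isopropyl-3-(triisopropylsilyloxy)cyclohexan-1-one; 6 (E)-(but-2-enyloxy)trimethylsilane
Product: 8 (E)-but-2-enyl (4R,5S)-4-isopropyl-5-(triisopropylsilyloxy)cyclohex-1-en-1-yl ether, via bis(but-2-enyl) ketal 7 (not isolated)
Conditions: 6 (2.5 equiv), Me3SiOTf (0.05 equiv), CH2Cl2, −78 °C; then i-Pr2NEt (1.6 equiv), Me3SiOTf (1.2 equiv), −78 → −20 °C
Reagents that add atoms: none
Why: Aprotic ketalisation with a silyl ether and catalytic silyl triflate gives 7; ionisation of 7 with Me3SiOTf and a hindered amine then removes a proton from the oxocarbenium ion (acetal-to-enol-ether elimination). Proton loss is expected at C5, the methylene that is neither crowded by the OTIPS-bearing carbon nor deactivated by a β-oxygen. No stereocentre is formed.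

Step 6
Reactants: 8 (E)-but-2-enyl (4R,5S)-4-isopropyl-5-(triisopropylsilyloxy)cyclohex-1-en-1-yl ether
Product: 9 (2R,4R,5S)-2-[(2S)-but-3-en-2-yl]-4-isopropyl-5-(triisopropylsilyloxy)cyclohexan-1-one (side chain on C5, α, trans to the isopropyl group)
Conditions: PhMe, 170 °C, sealed tube
Reagents that add atoms: none
Why: Claisen rearrangement. Bond formation at C5 is expected on the α face (axial attack, anti to the 7β-isopropyl group), and the chair transition state of the E-crotyl ether fixes C4 relative to C5. The neutral medium should leave the epimerisable C5 centre alone.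

Step 7
Reactants: 9 (2R,4R,5S)-2-[(2S)-but-3-en-2-yl]-4-isopropyl-5-(triisopropylsilyloxy)cyclohexan-1-one
Product: 10 (2R)-2-[(1R,4S,5R)-5-isopropyl-2-oxo-4-(triisopropylsilyloxy)cyclohexyl]propanal
Conditions: O3, CH2Cl2, −78 °C; PPh3, −78 → 23 °C
Reagents that add atoms: ozone, [O-][O+]=O
Why: Ozonolysis of the only C=C bond with a neutral reductive work-up. Nothing in the conditions enolises the ketone or the new aldehyde, so C5 and C4 are kept.

Step 8
Reactants: 10 (2R)-2-[(1R,4S,5R)-5-isopropyl-2-oxo-4-(triisopropylsilyloxy)cyclohexyl]propanal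
Product: 11 dibenzyl acetal of 10, 2-[1,1-bis(benzyloxy)propan-2-yl]-4-isopropyl-5-(triisopropylsilyloxy)cyclohexan-1-one (configuration as in 10)
Conditions: BnOSiMe3 (2.2 equiv), Me3SiOTf (0.05 equiv), CH2Cl2, −78 °C
Reagents that add atoms: benzyloxytrimethylsilane, C[Si](C)(C)OCc1ccccc1
Why: Aprotic acetalisation with a silyl ether and catalytic silyl triflate; at −78 °C the aldehyde reacts far faster than the α-branched ketone. Benzyl is chosen so that the C3 ether left by the key step can be removed by hydrogenolysis.

Step 9
Reactants: 11 2-[1,1-bis(benzyloxy)propan-2-yl]-4-isopropyl-5-(triisopropylsilyloxy)cyclohexan-1-one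
Product: 12 2-[1,1-bis(benzyloxy)propan-2-yl]-4-isopropyl-5-(triisopropylsilyloxy)-1-vinylcyclohexan-1-ol (vinyl β and trans to the C5 side chain, 10α-OH)
Conditions: CH2=CHMgBr, CeCl3, THF, −78 °C
Reagents that add atoms: vinylmagnesium bromide, C=C[Mg]Br
Why: 1,2-Addition of the organocerium reagent, which is too weakly basic to enolise the epimerisable ketone. The nucleophile should enter anti to the C5 side chain. The C10 configuration is lost again in step 11 and only has to allow vinyl and side chain to become gauche.

Step 10
Reactants: 12 2-[1,1-bis(benzyloxy)propan-2-yl]-4-isopropyl-5-(triisopropylsilyloxy)-1-vinylcyclohexan-1-ol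
Product: 13 triethylsilyl ether of 12, the 1-vinylcyclohexyl triethylsilyl ether carrying the 1,1-bis(benzyloxy)propan-2-yl group on C5 (7β-isopropyl, 8α-OTIPS, 10α-OSiEt3)
Conditions: KN(SiMe3)2, THF, −78 °C; Et3SiCl, −78 → 0 °C
Reagents that add atoms: chlorotriethylsilane, CC[Si](Cl)(CC)CC
Why: Silylation of the hindered tertiary alcohol through its potassium alkoxide. Silyl triflates are avoided because, with amine bases, they ionise acetals.

Step 11
Reactants: 13 1-vinylcyclohexyl triethylsilyl ether carrying the 1,1-bis(benzyloxy)propan-2-yl group on C5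
Product: 15 3α-benzyloxy-8α-(triisopropylsilyloxy)-14-nor-1αH,4αH,5βH-guaian-10-one, via cis-fused 1βH ketone 14 (not isolated)
Conditions: SnCl4 (1.5 equiv), CH2Cl2, −78 → −23 °C; then NaOMe, MeOH, −23 → 0 °C
Reagents that add atoms: none
Why: SnCl4 ionises the dibenzyl acetal to the E-oxocarbenium ion at C3, the vinyl terminus C2 attacks it through a chair (C3, C4, C5, C10, C1, C2) with the C4 methyl and the C3 benzyloxy group equatorial, and the charge developing at C1 is quenched by the shift of the C10–C5 bond to C1 with loss of the silyl group to chloride, leaving the C10 ketone; this is a Prins cyclisation ended by a pinacol shift, the known ring-enlarging cyclopentane annulation of 1-alkenylcycloalkanol silyl ethers, here in its less favourable plain-vinyl form. The carbocycle first formed is six-membered (6-endo with respect to the vinyl group, exo with respect to the oxocarbenium ion); the 1,2-shift contracts it to the cyclopentane by making C1–C5 and at the same time enlarges the cyclohexane to the cycloheptanone, so the seven-membered ring arises by ring expansion and not by closure of a chain. C5 migrates suprafacially with retention, so the C5/C7 relationship set in steps 1 and 6 is carried over unchanged. C3 is set by the equatorial benzyloxy group of the chair (3α) and is of no consequence, since it later becomes a ketone. C1 is formed cis to H-5 in 14, because C10 leaves the new ring on the face opposite to H-5; methoxide, which also destroys Et3SiCl and the tin chlorides, then equilibrates C1 through the enolate to the trans-fused ketone 15, expected to be the more stable epimer by analogy with other 10-oxo-14-norguaianes. The step needs ionisation of the acetal rather than of the tertiary allylic silyl ether (the acetal is the more basic site and both silyl ethers are hindered and non-chelating), migration of C5 rather than C9 (only the C5 shift gives a fused and not a bridged ketone) and survival of the β-silyloxy group during a short, cold exposure to base.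

Step 12
Reactants: 15 3α-benzyloxy-8α-(triisopropylsilyloxy)-14-nor-1αH,4αH,5βH-guaian-10-one
Product: 16 3α-benzyloxy-8α-(triisopropylsilyloxy)-1αH,4αH,5βH-guaian-10α-ol
Conditions: MeAl(OAr)2 (Ar = 2,6-di-tert-butyl-4-methylphenyl; from Me3Al and 2 ArOH), PhMe, −78 °C; MeLi, −78 °C
Reagents that add atoms: methyllithium, [Li]C
Why: Addition to a ketone precomplexed with a bulky aluminium phenoxide. The Lewis acid occupies the open equatorial side, so methyllithium should attack along the axial direction, here the β face anti to the axial H-1, giving the equatorial 10α-alcohol. Complexation also suppresses enolisation toward C9 and with it loss of the β-silyloxy group.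

Step 13
Reactants: 16 3α-benzyloxy-8α-(triisopropylsilyloxy)-1αH,4αH,5βH-guaian-10α-ol
Product: 17 8α-(triisopropylsilyloxy)-1αH,4αH,5βH-guaiane-3α,10α-diol
Conditions: H2 (1 atm), Pd/C, EtOAc, 23 °C
Reagents that add atoms: none
Why: Hydrogenolysis of the benzyl ether. No C=C bond is present at this stage, and the silyl ether and the tertiary alcohol are inert.

Step 14
Reactants: 17 8α-(triisopropylsilyloxy)-1αH,4αH,5βH-guaiane-3α,10α-diol
Product: 18 10α-hydroxy-8α-(triisopropylsilyloxy)-1αH,4αH,5βH-guaian-3-one
Conditions: Pr4N[RuO4] (5 mol %), N-methylmorpholine N-oxide, 4 Å molecular sieves, CH2Cl2, 23 °C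
Reagents that add atoms: none
Why: Ley–Griffith oxidation of the only secondary alcohol; the tertiary alcohol cannot be oxidised.

Step 15
Reactants: 18 10α-hydroxy-8α-(triisopropylsilyloxy)-1αH,4αH,5βH-guaian-3-one
Product: 19 10α-hydroxy-8α-(triisopropylsilyloxy)-1αH,5βH-guai-3-en-3-yl trifluoromethanesulfonate
Conditions: i-Pr2NMgBr (from EtMgBr and i-Pr2NH, 2.5 equiv), Et2O–THF, 23 °C; PhNTf2, 0 → 23 °C
Reagents that add atoms: N-phenylbis(trifluoromethanesulfonimide), FC(F)(F)S(=O)(=O)N(c1ccccc1)S(=O)(=O)C(F)(F)F
Why: The magnesium amide gives the equilibrated enolate, which for a 2-methylcyclopentanone is the more substituted C3=C4 enolate; the sulfonimide traps it on oxygen. The tertiary magnesium alkoxide at C10 is too hindered to be sulfonylated. C4 ceases to be a stereocentre here.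

Step 16
Reactants: 19 10α-hydroxy-8α-(triisopropylsilyloxy)-1αH,5βH-guai-3-en-3-yl trifluoromethanesulfonate
Product: 20 8α-(triisopropylsilyloxy)-1αH,5βH-guai-3-en-10α-ol
Conditions: Pd(OAc)2 (5 mol %), PPh3, HCO2H, n-Bu3N, DMF, 60 °C
Reagents that add atoms: none
Why: Reduction of an enol triflate by zerovalent palladium formed in situ (oxidative addition, formate exchange, loss of CO2, C–H reductive elimination). The double bond stays where the triflate placed it.

Step 17
Reactants: 20 8α-(triisopropylsilyloxy)-1αH,5βH-guai-3-en-10α-ol
Product: 21 1αH,5βH-guai-3-ene-8α,10α-diol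
Conditions: Bu4NF, THF, 23 → 45 °C
Reagents that add atoms: none
Why: Fluoride cleavage of the silyl ether; nothing else in 20 reacts with fluoride.

Step 18
Reactants: 21 1αH,5βH-guai-3-ene-8α,10α-diol
Product: 22 10α-hydroxy-1αH,5βH-guai-3-en-8-one
Conditions: Pr4N[RuO4] (5 mol %), N-methylmorpholine N-oxide, 4 Å molecular sieves, CH2Cl2, 0 → 23 °C
Reagents that add atoms: none
Why: Ley–Griffith oxidation of the secondary C8 alcohol. The neutral medium should keep the β-hydroxy ketone from retro-aldol cleavage or dehydration and C7 from epimerising.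

Step 19
Reactants: 22 10α-hydroxy-1αH,5βH-guai-3-en-8-one
Product: 23 1αH,5βH-guai-3-ene-8β,10α-diol
Conditions: Me4NBH(OAc)3, MeCN–AcOH (1:1), −20 °C
Reagents that add atoms: none
Why: Hydroxyl-directed reduction of the Evans–Saksena type. The 10α-hydroxyl exchanges onto boron and delivers hydride intramolecularly to the α face of C8, giving the anti 1,3-diol, that is the 8β-alcohol. External attack anti to the 7β-isopropyl group points the same way.

Step 20
Reactants: 24 isovanillic acid, 3-hydroxy-4-methoxybenzoic acid
Product: 26 3-(tert-butyldimethylsilyloxy)-4-methoxybenzoic acid, via silyl ester 25 (not isolated)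
Conditions: t-BuMe2SiCl (2.3 equiv), imidazole, DMF, 23 °C; then AcOH, THF–H2O, 23 °C
Reagents that add atoms: tert-butyldimethylsilyl chloride, CC(C)(C)[Si](C)(C)Cl
Why: Silylation of both acidic sites, then hydrolysis of the far more labile silyl ester, leaves the aryl silyl ether.

Step 21
Reactants: 23 1αH,5βH-guai-3-ene-8β,10α-diol; 26 3-(tert-butyldimethylsilyloxy)-4-methoxybenzoic acid
Product: 27 10α-hydroxy-1αH,5βH-guai-3-en-8β-yl 3-(tert-butyldimethylsilyloxy)-4-methoxybenzoate
Conditions: EDC·HCl, DMAP, CH2Cl2, 0 → 23 °C
Reagents that add atoms: none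
Why: Steglich esterification. Only the secondary 8β-hydroxyl is acylated; the tertiary 10α-hydroxyl is inert, and C8 keeps its configuration because the C–O bond is not broken.

Step 22
Reactants: 27 10α-hydroxy-1αH,5βH-guai-3-en-8β-yl 3-(tert-butyldimethylsilyloxy)-4-methoxybenzoate
Product: 28 3α,4α-epoxy-10α-hydroxy-1αH,5βH-guaian-8β-yl 3-(tert-butyldimethylsilyloxy)-4-methoxybenzoate
Conditions: mCPBA, NaHCO3, CH2Cl2, 0 °C
Reagents that add atoms: 3-chloroperbenzoic acid, OOC(=O)c1cccc(Cl)c1
Why: Prilezhaev epoxidation of the only C=C bond. Attack on the α face is expected, anti to the pseudoaxial H-5 of the trans-fused cyclopentene and helped by hydrogen bonding of the peracid to the 10α-hydroxyl. Bicarbonate protects the trisubstituted epoxide from acid.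

Step 23
Reactants: 28 3α,4α-epoxy-10α-hydroxy-1αH,5βH-guaian-8β-yl 3-(tert-butyldimethylsilyloxy)-4-methoxybenzoate
Product: 29 3α,4α-epoxy-10α-hydroxy-1αH,5βH-guaian-8β-yl 3-hydroxy-4-methoxybenzoate (target, CNP0264062.2)
Conditions: Bu4NF, AcOH, THF, 0 °C
Reagents that add atoms: none
Why: Fluoride cleavage of the aryl silyl ether. Acetic acid buffers the medium so that neither phenoxide nor fluoride basicity endangers the aryl ester or the epoxide.

Compound list

1 | (R)-cryptone, (4R)-4-isopropylcyclohex-2-en-1-one | O=C1C=C[C@@H](C(C)C)CC1 | starting material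
2 | (1R,5R,6R)-5-isopropyl-7-oxabicyclo[4.1.0]heptan-2-one | O=C1CC[C@H](C(C)C)[C@H]2O[C@@H]12 | intermediate
3 | (3S,4R)-3-hydroxy-4-isopropylcyclohexan-1-one | O=C1CC[C@H](C(C)C)[C@@H](O)C1 | intermediate
4 | (3S,4R)-4-isopropyl-3-(triisopropylsilyloxy)cyclohexan-1-one | O=C1CC[C@H](C(C)C)[C@@H](O[Si](C(C)C)(C(C)C)C(C)C)C1 | intermediate
5 | (E)-but-2-en-1-ol | C/C=C/CO | starting material
6 | (E)-(but-2-enyloxy)trimethylsilane | C/C=C/CO[Si](C)(C)C | intermediate
7 | (3S,4R)-1,1-bis[(E)-but-2-enyloxy]-4-isopropyl-3-(triisopropylsilyloxy)cyclohexane | C/C=C/COC1(OC/C=C/C)CC[C@H](C(C)C)[C@@H](O[Si](C(C)C)(C(C)C)C(C)C)C1 | intermediate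
8 | (E)-but-2-enyl (4R,5S)-4-isopropyl-5-(triisopropylsilyloxy)cyclohex-1-en-1-yl ether | C/C=C/COC1=CC[C@H](C(C)C)[C@@H](O[Si](C(C)C)(C(C)C)C(C)C)C1 | intermediate
9 | (2R,4R,5S)-2-[(2S)-but-3-en-2-yl]-4-isopropyl-5-(triisopropylsilyloxy)cyclohexan-1-one | C=C[C@H](C)[C@H]1C[C@H](C(C)C)[C@@H](O[Si](C(C)C)(C(C)C)C(C)C)CC1=O | intermediate
10 | (2R)-2-[(1R,4S,5R)-5-isopropyl-2-oxo-4-(triisopropylsilyloxy)cyclohexyl]propanal | O=C[C@H](C)[C@H]1C[C@H](C(C)C)[C@@H](O[Si](C(C)C)(C(C)C)C(C)C)CC1=O | intermediate
11 | 2-[1,1-bis(benzyloxy)propan-2-yl]-4-isopropyl-5-(triisopropylsilyloxy)cyclohexan-1-one (configuration as in 10) | c1ccccc1COC(OCc1ccccc1)[C@H](C)[C@H]1C[C@H](C(C)C)[C@@H](O[Si](C(C)C)(C(C)C)C(C)C)CC1=O | intermediate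
12 | 2-[1,1-bis(benzyloxy)propan-2-yl]-4-isopropyl-5-(triisopropylsilyloxy)-1-vinylcyclohexan-1-ol (vinyl trans to the side chain, 10α-OH) | c1ccccc1COC(OCc1ccccc1)[C@H](C)[C@H]1C[C@H](C(C)C)[C@@H](O[Si](C(C)C)(C(C)C)C(C)C)C[C@]1(O)C=C | intermediate
13 | triethylsilyl ether of 12 (key-step precursor) | c1ccccc1COC(OCc1ccccc1)[C@H](C)[C@H]1C[C@H](C(C)C)[C@@H](O[Si](C(C)C)(C(C)C)C(C)C)C[C@]1(O[Si](CC)(CC)CC)C=C | intermediate
14 | 3α-benzyloxy-8α-(triisopropylsilyloxy)-14-nor-1βH,4αH,5βH-guaian-10-one (cis-fused) | CC(C)[Si](C(C)C)(C(C)C)O[C@H]1CC(=O)[C@H]2C[C@@H](OCc3ccccc3)[C@H](C)[C@H]2C[C@@H]1C(C)C | intermediate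
15 | 3α-benzyloxy-8α-(triisopropylsilyloxy)-14-nor-1αH,4αH,5βH-guaian-10-one (trans-fused) | CC(C)[Si](C(C)C)(C(C)C)O[C@H]1CC(=O)[C@@H]2C[C@@H](OCc3ccccc3)[C@H](C)[C@H]2C[C@@H]1C(C)C | intermediate
16 | 3α-benzyloxy-8α-(triisopropylsilyloxy)-1αH,4αH,5βH-guaian-10α-ol | CC(C)[Si](C(C)C)(C(C)C)O[C@H]1C[C@@](C)(O)[C@@H]2C[C@@H](OCc3ccccc3)[C@H](C)[C@H]2C[C@@H]1C(C)C | intermediate
17 | 8α-(triisopropylsilyloxy)-1αH,4αH,5βH-guaiane-3α,10α-diol | CC(C)[Si](C(C)C)(C(C)C)O[C@H]1C[C@@](C)(O)[C@@H]2C[C@@H](O)[C@H](C)[C@H]2C[C@@H]1C(C)C | intermediate
18 | 10α-hydroxy-8α-(triisopropylsilyloxy)-1αH,4αH,5βH-guaian-3-one | CC(C)[Si](C(C)C)(C(C)C)O[C@H]1C[C@@](C)(O)[C@@H]2CC(=O)[C@H](C)[C@H]2C[C@@H]1C(C)C | intermediate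
19 | 10α-hydroxy-8α-(triisopropylsilyloxy)-1αH,5βH-guai-3-en-3-yl trifluoromethanesulfonate | CC(C)[Si](C(C)C)(C(C)C)O[C@H]1C[C@@](C)(O)[C@@H]2CC(OS(=O)(=O)C(F)(F)F)=C(C)[C@H]2C[C@@H]1C(C)C | intermediate
20 | 8α-(triisopropylsilyloxy)-1αH,5βH-guai-3-en-10α-ol | CC(C)[Si](C(C)C)(C(C)C)O[C@H]1C[C@@](C)(O)[C@@H]2CC=C(C)[C@H]2C[C@@H]1C(C)C | intermediate
21 | 1αH,5βH-guai-3-ene-8α,10α-diol | O[C@H]1C[C@@](C)(O)[C@@H]2CC=C(C)[C@H]2C[C@@H]1C(C)C | intermediate
22 | 10α-hydroxy-1αH,5βH-guai-3-en-8-one | O=C1C[C@@](C)(O)[C@@H]2CC=C(C)[C@H]2C[C@@H]1C(C)C | intermediate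
23 | 1αH,5βH-guai-3-ene-8β,10α-diol | O[C@@H]1C[C@@](C)(O)[C@@H]2CC=C(C)[C@H]2C[C@@H]1C(C)C | intermediate
24 | isovanillic acid, 3-hydroxy-4-methoxybenzoic acid | COc1ccc(C(=O)O)cc1O | starting material
25 | tert-butyldimethylsilyl 3-(tert-butyldimethylsilyloxy)-4-methoxybenzoate | COc1ccc(C(=O)O[Si](C)(C)C(C)(C)C)cc1O[Si](C)(C)C(C)(C)C | intermediate
26 | 3-(tert-butyldimethylsilyloxy)-4-methoxybenzoic acid | COc1ccc(C(=O)O)cc1O[Si](C)(C)C(C)(C)C | intermediate
27 | 10α-hydroxy-1αH,5βH-guai-3-en-8β-yl 3-(tert-butyldimethylsilyloxy)-4-methoxybenzoate | COc1ccc(C(=O)O[C@@H]2C[C@@](C)(O)[C@@H]3CC=C(C)[C@H]3C[C@@H]2C(C)C)cc1O[Si](C)(C)C(C)(C)C | intermediate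
28 | 3α,4α-epoxy-10α-hydroxy-1αH,5βH-guaian-8β-yl 3-(tert-butyldimethylsilyloxy)-4-methoxybenzoate | COc1ccc(C(=O)O[C@@H]2C[C@@](C)(O)[C@@H]3C[C@H]4O[C@@]4(C)[C@H]3C[C@@H]2C(C)C)cc1O[Si](C)(C)C(C)(C)C | intermediate
29 | 3α,4α-epoxy-10α-hydroxy-1αH,5βH-guaian-8β-yl 3-hydroxy-4-methoxybenzoate (CNP0264062.2) | COc1ccc(C(=O)O[C@@H]2C[C@@](C)(O)[C@@H]3C[C@H]4O[C@@]4(C)[C@H]3C[C@@H]2C(C)C)cc1O | target

Total step count: 23. Longest linear sequence: 21 steps (steps 1–3, 5–19 and 21–23, from 1 to 29); steps 4 and 20 make the two side components.

Steps least certain to work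

Step 11 (key step). The cation–olefin closure may be slow, because a plain vinyl group leads to a secondary cation and the reactive chair must carry the isopropyl group and both silyloxy groups axial. Ionisation of the tertiary allylic silyl ether, or proton loss from the oxocarbenium ion, could then compete. In the base stage, β-elimination of the C8 silyloxy group after enolisation toward C9, or an unfavourable cis/trans equilibrium, could erode the product. The fallback replaces the vinyl group by a donor-substituted alkene. It sets out from 11: addition of CH2=C(SPh)Li with CeCl3 gives the 1-(phenylthio)vinyl carbinol F4, and KN(SiMe3)2 with Et3SiCl gives its triethylsilyl ether F5. SnCl4 then closes the ring through a sulfur-stabilised cation at C1, and the ring-enlarging shift gives the 1-(phenylthio) ketone F6. SmI2 in THF–MeOH cleaves the C1–S bond and NaOMe equilibrates C1. The fallback returns to the route at 15.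

Step 5. Enolisation may take place toward C9 instead of C5, or the crotyl oxocarbenium ion may fragment before it is deprotonated; either would divert material from 8. The fallback fixes the regiochemistry at an isolable stage and sets out from 4. Kinetic deprotonation with LiN(i-Pr)2 and trapping with PhNTf2 gives the enol triflate (4R,5S)-4-isopropyl-5-(triisopropylsilyloxy)cyclohex-1-en-1-yl trifluoromethanesulfonate F1. Miyaura borylation (bis(pinacolato)diboron, PdCl2(PPh3)2, PPh3, KOPh, PhMe, 50 °C) gives the alkenylboronate F2. A Chan–Lam-type etherification with 5 (Cu(OAc)2, Et3N, 23 °C) returns to the route at 8.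

Step 6. At 170 °C the preference for bond formation on the α face of C5 may be small, and some thermal epimerisation of the product is possible. The fallback forms the same bond at −78 °C, where the same bias counts for more, and sets out from 4. The lithium enolate (LiN(i-Pr)2, THF, −78 °C) adds to (E)-1-nitropropene to give the nitro ketone F3, whose C4 configuration is immaterial and is drawn as in 10. A Nef reaction through ozonolysis of the nitronate (NaOMe, MeOH, −78 °C; O3; Me2S) returns to the route at 10.

Step 12. Methyllithium may attack from the α face, or enolise the ketone, if the seven-membered ring does not present its faces as a cyclohexanone does.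

Step 22. Facial selectivity may be poor if the steric bias of the cyclopentene is small and the peracid is not guided by the 10α-hydroxyl. The fallback uses metal-alkoxide delivery before acylation and sets out from 23. VO(acac)2 and t-BuOOH in CH2Cl2 epoxidise the bishomoallylic alcohol from the face of the 10α-oxygen, giving the epoxy diol F7. Esterification with 26 under the conditions of step 21 returns to the route at 28.

## Further compounds

F1 | step 5 | (4R,5S)-4-isopropyl-5-(triisopropylsilyloxy)cyclohex-1-en-1-yl trifluoromethanesulfonate | O=S(=O)(OC1=CC[C@H](C(C)C)[C@@H](O[Si](C(C)C)(C(C)C)C(C)C)C1)C(F)(F)F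
F2 | step 5 | 2-[(4R,5S)-4-isopropyl-5-(triisopropylsilyloxy)cyclohex-1-en-1-yl]-4,4,5,5-tetramethyl-1,3,2-dioxaborolane | CC1(C)OB(OC1(C)C)C1=CC[C@H](C(C)C)[C@@H](O[Si](C(C)C)(C(C)C)C(C)C)C1
F3 | step 6 | 4-isopropyl-2-(1-nitropropan-2-yl)-5-(triisopropylsilyloxy)cyclohexan-1-one (ring configuration as in 10) | [O-][N+](=O)C[C@H](C)[C@H]1C[C@H](C(C)C)[C@@H](O[Si](C(C)C)(C(C)C)C(C)C)CC1=O
F4 | step 11 | 2-[1,1-bis(benzyloxy)propan-2-yl]-4-isopropyl-1-[1-(phenylthio)vinyl]-5-(triisopropylsilyloxy)cyclohexan-1-ol (configuration as in 12) | c1ccccc1COC(OCc1ccccc1)[C@H](C)[C@H]1C[C@H](C(C)C)[C@@H](O[Si](C(C)C)(C(C)C)C(C)C)C[C@]1(O)C(=C)Sc1ccccc1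
F5 | step 11 | triethylsilyl ether of F4 | c1ccccc1COC(OCc1ccccc1)[C@H](C)[C@H]1C[C@H](C(C)C)[C@@H](O[Si](C(C)C)(C(C)C)C(C)C)C[C@]1(O[Si](CC)(CC)CC)C(=C)Sc1ccccc1
F6 | step 11 | 3α-benzyloxy-1β-(phenylthio)-8α-(triisopropylsilyloxy)-14-nor-4αH,5βH-guaian-10-one | CC(C)[Si](C(C)C)(C(C)C)O[C@H]1CC(=O)[C@@]2(Sc3ccccc3)C[C@@H](OCc3ccccc3)[C@H](C)[C@H]2C[C@@H]1C(C)C
F7 | step 22 | 3α,4α-epoxy-1αH,5βH-guaiane-8β,10α-diol | O[C@@H]1C[C@@](C)(O)[C@@H]2C[C@H]3O[C@@]3(C)[C@H]2C[C@@H]1C(C)C
A1 | alternative 1 | 9-bromo-9,10-seco-1αH,5βH-guai-3-ene-8,10-dione | CC(=O)[C@@H]1CC=C(C)[C@H]1C[C@H](C(C)C)C(=O)CBr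
A2 | alternative 1 | 10α-hydroxy-1αH,5βH-guai-3-en-8-one (identical with 22) | O=C1C[C@@](C)(O)[C@@H]2CC=C(C)[C@H]2C[C@@H]1C(C)C
A3 | alternative 2 | 8β-acetoxyeudesma-1,4-dien-3-one (7β-isopropyl, 10β-methyl) | CC(=O)O[C@@H]1C[C@@]2(C)C=CC(=O)C(C)=C2C[C@@H]1C(C)C
A4 | alternative 2 | 8β-acetoxy-10α-hydroxy-1αH-guai-4-en-3-one | CC(=O)O[C@@H]1C[C@@](C)(O)[C@@H]2CC(=O)C(C)=C2C[C@@H]1C(C)C
A5 | alternative 3 | [(4R,5S)-5-(tert-butyldimethylsilyloxy)-4-isopropylcyclohex-1-en-1-yl]oxytrimethylsilane | C[Si](C)(C)OC1=CC[C@H](C(C)C)[C@@H](O[Si](C)(C)C(C)(C)C)C1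
A6 | alternative 3 | 6-(tert-butyldimethylsilyloxy)-5-isopropylcyclohept-2-en-1-one (7β-isopropyl, 8α-silyloxy in guaiane numbering) | O=C1C=CC[C@H](C(C)C)[C@@H](O[Si](C)(C)C(C)(C)C)C1
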